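**Retrosynthetic overview**
- The ester oxygen sits on a quaternary ring carbon that is homoallylic to the ring alkene (O–C1–C2–C3=C4–CH3 of the cyclohexene). This 1‑oxy‑3‑ene array is the retron of a cyclopropylcarbinyl→homoallyl opening: adding a C1–C3 bond folds the cyclohexene into the bicyclo[3.1.0]hexane of (1S,5S)‑sabinene.
- Key step: acid‑catalysed union of (1S,5S)‑sabinene with 4‑methoxy‑3,5‑diprenylbenzoic acid. It forms the tertiary ester C–O bond, expands the five‑membered ring by the cyclopropane CH2, places the trisubstituted alkene and sets the stereocentre by inversion.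
- The cyclopropane bond is a temporary bond: it is made by hydroxyl‑directed Simmons–Smith reaction on (S)‑3‑isopropylcyclopent‑2‑en‑1‑ol (CBS reduction), stores the quaternary configuration, and is cut in the key step.
- Acid part: double α‑selective Suzuki–Miyaura prenylation of methyl 3,5‑dibromo‑4‑methoxybenzoate, then saponification.
- Ring order: arene and cyclopentene are bought; cyclopropane (step 6); cyclohexene by one‑carbon expansion of the cyclopentane (step 9).

Key step: step 9

Assumption: (1S,5S)‑sabinene, the enantiomer of the abundant natural form, is not taken as a bulk commercial material and is therefore made enantioselectively in steps 4–8.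

Remark: the configuration needed was derived from the target SMILES. The carbinol carbon is (R), and inversion at C1 of the bicycle requires (1S,5S)‑sabinene.

**Route**

Step 1
Reactants: 1 methyl 3,5‑dibromo‑4‑hydroxybenzoate
Product: 2 methyl 3,5‑dibromo‑4‑methoxybenzoate
Conditions: MeI, K2CO3, DMF, rt
Reagents that add atoms: iodomethane, CI
Why: Williamson O‑methylation of the acidic 2,6‑dibromophenol should proceed cleanly while the methyl ester is inert to carbonate.

Step 2
Reactants: 2 methyl 3,5‑dibromo‑4‑methoxybenzoate; 3 prenylboronic acid pinacol ester (2.6 equiv)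
Product: 5 methyl 4‑methoxy‑3,5‑bis(3‑methylbut‑2‑en‑1‑yl)benzoate, via monoprenyl aryl bromide 4 (not isolated)
Conditions: Pd precatalyst with a bulky di‑tert‑butylbiarylphosphine (t‑BuXPhos class, linear‑selective), K3PO4 (aq), MeCN, 70 °C
Reagents that add atoms: none
Why: Ligand‑controlled α‑selective Suzuki–Miyaura allylation should deliver the prenyl group through its unsubstituted CH2 terminus to both aryl bromides.

Step 3
Reactants: 5 methyl 4‑methoxy‑3,5‑bis(3‑methylbut‑2‑en‑1‑yl)benzoate
Product: 7 4‑methoxy‑3,5‑bis(3‑methylbut‑2‑en‑1‑yl)benzoic acid, via lithium carboxylate 6 (not isolated)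
Conditions: LiOH, THF/MeOH/H2O, 40 °C; then 1 M HCl to pH 3, 0 °C
Reagents that add atoms: lithium hydroxide, [Li+].[OH-]
Why: Saponification of an unhindered methyl benzoate should leave the prenyl alkenes and the aryl methyl ether untouched, and the cold, brief acidification spares the alkenes.

Step 4
Reactants: 8 3‑ethoxycyclopent‑2‑en‑1‑one; 9 isopropylmagnesium chloride
Product: 11 3‑(propan‑2‑yl)cyclopent‑2‑en‑1‑one, via magnesium alkoxide adduct 10 (not isolated)
Conditions: i‑PrMgCl (1.3 equiv), THF, 0 °C; then 1 M HCl, rt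
Reagents that add atoms: water, O
Why: Stork–Danheiser sequence: 1,2‑addition to the vinylogous ester followed by acid hydrolysis with allylic transposition should give the 3‑substituted enone.

Step 5
Reactants: 11 3‑(propan‑2‑yl)cyclopent‑2‑en‑1‑one
Product: 12 (1S)‑3‑(propan‑2‑yl)cyclopent‑2‑en‑1‑ol
Conditions: (R)‑Me‑CBS (10 mol %), BH3·SMe2 (0.7 equiv), THF, −20 °C; MeOH quench
Reagents that add atoms: none
Why: Corey–Bakshi–Shibata reduction: catalyst‑controlled 1,2‑hydride delivery with the alkenyl arm acting as the large group should give the (S)‑carbinol from the (R)‑catalyst.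

Step 6
Reactants: 12 (1S)‑3‑(propan‑2‑yl)cyclopent‑2‑en‑1‑ol
Product: 13 (1R,2S,5S)‑5‑(propan‑2‑yl)bicyclo[3.1.0]hexan‑2‑ol (hydroxyl cis to the cyclopropane CH2)
Conditions: Et2Zn (3 equiv), CH2I2 (3 equiv), CH2Cl2, −10 °C → rt
Reagents that add atoms: diiodomethane, ICI
Why: Hydroxyl‑directed Simmons–Smith cyclopropanation (Furukawa variant) should deliver CH2 to the alkene face syn to the zinc‑bound oxygen, so the carbinol centre sets both ring‑fusion centres, including the quaternary i‑Pr‑bearing carbon.

Step 7
Reactants: 13 (1R,2S,5S)‑5‑(propan‑2‑yl)bicyclo[3.1.0]hexan‑2‑ol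
Product: 14 (1R,5S)‑5‑(propan‑2‑yl)bicyclo[3.1.0]hexan‑2‑one
Conditions: Dess–Martin periodinane (1.3 equiv), pyridine, CH2Cl2, 0 °C → rt
Reagents that add atoms: none
Why: Buffered Dess–Martin oxidation of the secondary cyclopropylcarbinol should give the ketone without ionisation, and the ring‑fusion centres cannot epimerise because they are locked in the cyclopropane.

Step 8
Reactants: 14 (1R,5S)‑5‑(propan‑2‑yl)bicyclo[3.1.0]hexan‑2‑one
Product: 15 (1S,5S)‑4‑methylidene‑1‑(propan‑2‑yl)bicyclo[3.1.0]hexane [(1S,5S)‑sabinene]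
Conditions: Ph3PCH3Br (1.5 equiv), KOt‑Bu (1.4 equiv), Et2O, 0 °C → rt; pentane/silica plug, careful concentration (volatile)
Reagents that add atoms: methyltriphenylphosphonium bromide, C[P+](c1ccccc1)(c1ccccc1)c1ccccc1.[Br-]
Why: Wittig methylenation under non‑acidic conditions should convert the cyclopropyl ketone to the exocyclic alkene with the cyclopropane intact.

Step 9
Reactants: 7 4‑methoxy‑3,5‑bis(3‑methylbut‑2‑en‑1‑yl)benzoic acid (1.0 equiv); 15 (1S,5S)‑sabinene (1.5 equiv)
Product: 17 (1R)‑4‑methyl‑1‑(propan‑2‑yl)cyclohex‑3‑en‑1‑yl 4‑methoxy‑3,5‑bis(3‑methylbut‑2‑en‑1‑yl)benzoate (target), via thujyl cation 16 (not isolated)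
Conditions: HNTf2 (2–5 mol %), CH2Cl2 (0.5 M), −40 → −20 °C; Et3N quench
Reagents that add atoms: none
Why: Catalytic triflimide should protonate the exocyclic methylene of 15, which is far more basic than the trisubstituted prenyl and product alkenes because the tertiary cation is cyclopropyl‑stabilised, to give cation 16 with its charge shared by the strained C1–C5 bond; the carboxyl oxygen of 7 then attacks the quaternary cyclopropane carbon C1 anti to that bond while its electron pair becomes the ring C=C, so the five‑membered ring grows by the cyclopropane CH2 and the hindered tertiary ester forms in the same event. The closest known reaction types are the acid‑catalysed hydration of sabinene and α‑thujene to terpinen‑4‑ol, stereoinvertive cyclopropylcarbinyl‑to‑homoallyl substitution at quaternary cyclopropane carbons, and the acid‑catalysed addition of carboxylic acids to terpene alkenes with skeletal rearrangement. No ring is closed by bond formation: the six‑membered ring is the periphery of the bicyclo[3.1.0]hexane and is released by cleaving the bond shared by the two small rings. The single stereocentre is controlled by the configuration of C1 in 15 (set in step 6) and is transferred with inversion because the nucleophile can only enter opposite the departing C5, so (1S)‑15 should give the (R)‑ester. The step needs internal (C1–C5) rather than external (C5–C6) cyclopropane cleavage, which the tertiary i‑Pr‑bearing C1 and the relief of bicyclic strain secure, and it needs capture ahead of proton loss or collapse to the achiral classical terpinen‑4‑yl cation, which low temperature, high concentration, a non‑nucleophilic counter‑ion and excess 15 should favour. Any ester formed kinetically at C4 is a tertiary cyclopropylcarbinyl ester that should re‑ionise under the conditions and drain to the ring‑expanded product.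

**Compound list**
1 | methyl 3,5‑dibromo‑4‑hydroxybenzoate | COC(=O)c1cc(Br)c(O)c(Br)c1 | starting material
2 | methyl 3,5‑dibromo‑4‑methoxybenzoate | COC(=O)c1cc(Br)c(OC)c(Br)c1 | intermediate
3 | 4,4,5,5‑tetramethyl‑2‑(3‑methylbut‑2‑en‑1‑yl)‑1,3,2‑dioxaborolane (prenylboronic acid pinacol ester) | CC(C)=CCB1OC(C)(C)C(C)(C)O1 | starting material
4 | methyl 3‑bromo‑4‑methoxy‑5‑(3‑methylbut‑2‑en‑1‑yl)benzoate | COC(=O)c1cc(Br)c(OC)c(CC=C(C)C)c1 | intermediate
5 | methyl 4‑methoxy‑3,5‑bis(3‑methylbut‑2‑en‑1‑yl)benzoate | COC(=O)c1cc(CC=C(C)C)c(OC)c(CC=C(C)C)c1 | intermediate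
6 | lithium 4‑methoxy‑3,5‑bis(3‑methylbut‑2‑en‑1‑yl)benzoate | [Li+].[O-]C(=O)c1cc(CC=C(C)C)c(OC)c(CC=C(C)C)c1 | intermediate
7 | 4‑methoxy‑3,5‑bis(3‑methylbut‑2‑en‑1‑yl)benzoic acid | OC(=O)c1cc(CC=C(C)C)c(OC)c(CC=C(C)C)c1 | intermediate
8 | 3‑ethoxycyclopent‑2‑en‑1‑one | CCOC1=CC(=O)CC1 | starting material
9 | isopropylmagnesium chloride | CC(C)[Mg]Cl | starting material
10 | chloromagnesium 3‑ethoxy‑1‑(propan‑2‑yl)cyclopent‑2‑en‑1‑olate (racemic; centre lost on hydrolysis) | CCOC1=CC(O[Mg]Cl)(C(C)C)CC1 | intermediate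
11 | 3‑(propan‑2‑yl)cyclopent‑2‑en‑1‑one | CC(C)C1=CC(=O)CC1 | intermediate
12 | (1S)‑3‑(propan‑2‑yl)cyclopent‑2‑en‑1‑ol | O[C@@H]1C=C(C(C)C)CC1 | intermediate
13 | (1R,2S,5S)‑5‑(propan‑2‑yl)bicyclo[3.1.0]hexan‑2‑ol | O[C@H]1CC[C@@]2(C(C)C)C[C@@H]12 | intermediate
14 | (1R,5S)‑5‑(propan‑2‑yl)bicyclo[3.1.0]hexan‑2‑one | O=C1CC[C@@]2(C(C)C)C[C@@H]12 | intermediate
15 | (1S,5S)‑4‑methylidene‑1‑(propan‑2‑yl)bicyclo[3.1.0]hexane, (1S,5S)‑sabinene | C=C1CC[C@@]2(C(C)C)C[C@@H]12 | intermediate
16 | (1S,5S)‑4‑methyl‑1‑(propan‑2‑yl)bicyclo[3.1.0]hexan‑4‑ylium (thujyl cation, triflimide ion pair) | C[C+]1CC[C@@]2(C(C)C)C[C@@H]12 | intermediate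
17 | (1R)‑4‑methyl‑1‑(propan‑2‑yl)cyclohex‑3‑en‑1‑yl 4‑methoxy‑3,5‑bis(3‑methylbut‑2‑en‑1‑yl)benzoate | COc1c(CC=C(C)C)cc(C(=O)O[C@@]2(C(C)C)CC=C(C)CC2)cc1CC=C(C)C | target

**Summary and risks**

Total step count: 9. Longest linear sequence: 6 steps (steps 4–9); the acid arm is 3 steps (1–3).

Steps most likely to fail:

1. Step 9. The cation may lose a proton (elimination to terpinene‑type dienes) faster than it is captured by the weakly nucleophilic acid. Enantiopurity may erode through opening to the achiral classical cation, and the acid catalyst may attack the prenyl alkenes. Fallback, setting out from 15 and 7 and returning at 17: 15 is hydrated with dilute aqueous H2SO4 in acetone at 0 °C, the known ring‑expanding hydration of this skeleton, to (R)‑terpinen‑4‑ol F1. Acid 7 is converted under neutral conditions with 1‑chloro‑N,N,2‑trimethylprop‑1‑en‑1‑amine in CH2Cl2 to 4‑methoxy‑3,5‑bis(3‑methylbut‑2‑en‑1‑yl)benzoyl chloride F2. F1 is deprotonated with n‑BuLi in THF at −78 °C to lithium (R)‑terpinen‑4‑olate F3, which is acylated by F2 to give 17.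

2. Step 2. Regiocontrol of allyl transfer may be lost (γ‑attack giving 1,1‑dimethylallyl isomers), the second coupling may stall, or the boronate may protodeboronate. Fallback, setting out from 2 and returning at 5: double Stille coupling with allyltributylstannane (Pd(PPh3)4, toluene, 100 °C) should pass through methyl 3‑allyl‑5‑bromo‑4‑methoxybenzoate F4 to methyl 3,5‑diallyl‑4‑methoxybenzoate F5. Double cross‑metathesis with excess 2‑methylbut‑2‑ene (second‑generation Ru benzylidene catalyst, CH2Cl2, 40 °C) should then pass through methyl 3‑allyl‑4‑methoxy‑5‑(3‑methylbut‑2‑en‑1‑yl)benzoate F6 to 5.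

3. Step 5. The catalyst may discriminate the two carbonyl faces poorly, because the two arms of the ketone differ little next to the carbonyl, and alkene hydroboration may compete. Fallback, setting out from 11 and returning at 12: Luche reduction (NaBH4, CeCl3·7H2O, MeOH, 0 °C) gives racemic 3‑(propan‑2‑yl)cyclopent‑2‑en‑1‑ol F7. Lipase‑catalysed kinetic resolution (Candida antarctica lipase B, vinyl acetate, MTBE, run past half conversion) is expected, by the empirical selectivity rule for secondary alcohols, to acylate the (R)‑enantiomer to (1R)‑3‑(propan‑2‑yl)cyclopent‑2‑en‑1‑yl acetate F8. The unreacted (S)‑alcohol 12 is separated by chromatography.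

**Further compounds**
F1 | step 9 | (1R)‑4‑methyl‑1‑(propan‑2‑yl)cyclohex‑3‑en‑1‑ol, (R)‑terpinen‑4‑ol | O[C@@]1(C(C)C)CC=C(C)CC1
F2 | step 9 | 4‑methoxy‑3,5‑bis(3‑methylbut‑2‑en‑1‑yl)benzoyl chloride | ClC(=O)c1cc(CC=C(C)C)c(OC)c(CC=C(C)C)c1
F3 | step 9 | lithium (1R)‑4‑methyl‑1‑(propan‑2‑yl)cyclohex‑3‑en‑1‑olate | [Li+].[O-][C@@]1(C(C)C)CC=C(C)CC1
F4 | step 2 | methyl 3‑allyl‑5‑bromo‑4‑methoxybenzoate | COC(=O)c1cc(Br)c(OC)c(CC=C)c1
F5 | step 2 | methyl 3,5‑diallyl‑4‑methoxybenzoate | COC(=O)c1cc(CC=C)c(OC)c(CC=C)c1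
F6 | step 2 | methyl 3‑allyl‑4‑methoxy‑5‑(3‑methylbut‑2‑en‑1‑yl)benzoate | COC(=O)c1cc(CC=C)c(OC)c(CC=C(C)C)c1
F7 | step 5 | racemic 3‑(propan‑2‑yl)cyclopent‑2‑en‑1‑ol | OC1C=C(C(C)C)CC1
F8 | step 5 | (1R)‑3‑(propan‑2‑yl)cyclopent‑2‑en‑1‑yl acetate | CC(=O)O[C@H]1C=C(C(C)C)CC1
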